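**Convention:** β is the face that carries the two ring-fusion hydrogens and α is the opposite face. Hydrindanes use indene numbering and decalins use naphthalene numbering.

**Assumption:** (S)-4-(TBSO)cyclopent-2-enone (C5 core plus a silyl protecting group) is bought as such.

## Retrosynthetic overview
1. 21 ⇐ 20 by C-3 enolate hydroxylation. 20 ⇐ 18 by acetylation and E1cB elimination to the isopropylidene.
2. Key disconnection: 18 ⇐ 14 + acetone. The cyclopentanol is enlarged by one carbon. C-7a shifts from the carbinol carbon to a CHBr carbenoid carbon, and acetone traps the resulting enolate.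
3. 14 ⇐ 10 by ring-B adjustment: α'-acetoxylation, kinetic protonation at C-4, and hydride delivery from the β-face.
4. 10 ⇐ 6 + CH2Br2. 6 ⇐ 3 + 5 by double Michael annulation.
5. Ring order: chiral cyclopentane (bought), then ring B (annulation), then ring A (cyclopentane enlarged to cyclohexanone).

## Route

Step 1
Reactants: 1 (S)-4-[(tert-butyldimethylsilyl)oxy]cyclopent-2-en-1-one
Product: 3 (S)-4-methylcyclopent-2-en-1-one, via trans-3-methyl-4-silyloxycyclopentanone 2 (not isolated)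
Conditions: Me2CuLi (MeLi, CuI), Et2O, −78 °C; aq NH4Cl; crude, DBU (cat.), CH2Cl2, rt
Reagents that add atoms: lithium dimethylcuprate [Li+].C[Cu-]C
Why: Gilman conjugate addition anti to the silyloxy group sets the methyl-bearing centre, and E1cB loss of silanol moves the enone to the other side of the ring (1,4-addition/β-elimination).

Step 2
Reactants: 4 3-methylbut-3-en-2-one
Product: 5 tert-butyldimethyl[(3-methylbuta-1,3-dien-2-yl)oxy]silane
Conditions: TBSOTf, Et3N, Et2O, 0 °C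
Reagents that add atoms: tert-butyldimethylsilyl triflate CC(C)(C)[Si](C)(C)OS(=O)(=O)C(F)(F)F
Why: Soft enolisation of the methyl ketone gives the 2-silyloxydiene, and no stereocentre is formed.

Step 3
Reactants: 3 (S)-4-methylcyclopent-2-en-1-one; 5 tert-butyldimethyl[(3-methylbuta-1,3-dien-2-yl)oxy]silane
Product: 6 (3S,3aR,7aR)-5-[(tert-butyldimethylsilyl)oxy]-3,6-dimethyl-2,3,3a,4,7,7a-hexahydro-1H-inden-1-one (cis-fused; 3-Me β)
Conditions: Tf2NH (5 mol %), CH2Cl2, −78 → −20 °C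
Reagents that add atoms: none
Why: In this silylium-catalysed double Mukaiyama–Michael annulation the CH2 terminus of 5 adds to the β-carbon of 3 anti to the methyl (sets C-3a), and the transferred silyl enol ether then closes onto the activated isopropenyl ketone on the same face (sets C-7a, cis), which leaves the ring-B carbonyl masked and the cyclopentanone free.

Step 4
Reactants: 6 (3S,3aR,7aR)-5-[(tert-butyldimethylsilyl)oxy]-3,6-dimethyl-2,3,3a,4,7,7a-hexahydro-1H-inden-1-one; 7 dibromomethane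
Product: 9 (1S,3S,3aR,7aR)-5-[(tert-butyldimethylsilyl)oxy]-1-(dibromomethyl)-3,6-dimethyl-2,3,3a,4,7,7a-hexahydro-1H-inden-1-ol, via dibromomethyllithium 8 (not isolated)
Conditions: LDA added to 6 + CH2Br2, THF, −90 °C; aq NH4Cl
Reagents that add atoms: none
Why: Dibromomethyllithium adds 1,2 to the only free ketone from the β-face, and the new carbinol centre is erased again in step 8.

Step 5
Reactants: 9 (1S,3S,3aR,7aR)-5-[(tert-butyldimethylsilyl)oxy]-1-(dibromomethyl)-3,6-dimethyl-2,3,3a,4,7,7a-hexahydro-1H-inden-1-ol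
Product: 10 (1S,3S,3aR,7aS)-1-(dibromomethyl)-1-hydroxy-3,6-dimethyl-1,2,3,3a,4,7a-hexahydro-5H-inden-5-one
Conditions: Pd(OAc)2 (1.05 equiv), MeCN, 40 °C
Reagents that add atoms: none
Why: Saegusa–Ito dehydrosilylation of the regiodefined silyl enol ether, with β-hydride loss from the ring CH2, gives the endocyclic 2-methyl enone.

Step 6
Reactants: 10 (1S,3S,3aR,7aS)-1-(dibromomethyl)-1-hydroxy-3,6-dimethyl-1,2,3,3a,4,7a-hexahydro-5H-inden-5-one
Product: 11 (1S,3S,3aR,4S,7aR)-1-(dibromomethyl)-1-hydroxy-3,6-dimethyl-5-oxo-2,3,3a,4,5,7a-hexahydro-1H-inden-4-yl acetate (4β-OAc major)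
Conditions: Mn(OAc)3 (2.5 equiv), PhH–AcOH 10:1, reflux
Reagents that add atoms: manganese(III) acetate [Mn+3].CC(=O)[O-].CC(=O)[O-].CC(=O)[O-]
Why: Mn(III) α'-acetoxylation of enones attacks the only α'-CH2, and the epimer ratio does not matter because C-4 is reset in step 7.

Step 7
Reactants: 11 (1S,3S,3aR,4S,7aR)-1-(dibromomethyl)-1-hydroxy-3,6-dimethyl-5-oxo-2,3,3a,4,5,7a-hexahydro-1H-inden-4-yl acetate
Product: 14 (1S,3S,3aR,4R,5S,7aR)-1-(dibromomethyl)-1,5-dihydroxy-3,6-dimethyl-2,3,3a,4,5,7a-hexahydro-1H-inden-4-yl acetate (4α-OAc; 5α-OH), via bis-TMS enol ether 12 (not isolated), via 4α-acetoxy enone 13 (not isolated)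
Conditions: TMSOTf (2.2 equiv), Et3N, CH2Cl2, 0 °C; concentrate; MeOH, CeCl3·7H2O, −78 °C; then NaBH4, −78 °C
Reagents that add atoms: none
Why: Soft enolisation flattens C-4, kinetic axial protonation of the silyl enol ether from the open β-face places H-4 β and OAc α, and Luche 1,2-reduction delivers hydride from the same β-face because the axial C-3a–C-3 bond blocks the α-face, which gives the all-cis 4α,5α-dioxygenation.

Step 8
Reactants: 14 (1S,3S,3aR,4R,5S,7aR)-1-(dibromomethyl)-1,5-dihydroxy-3,6-dimethyl-2,3,3a,4,5,7a-hexahydro-1H-inden-4-yl acetate; 15 acetone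
Product: 18 (1R,4S,4aR,5R,6S,8aR)-6-hydroxy-1-(2-hydroxypropan-2-yl)-4,7-dimethyl-2-oxo-1,2,3,4,4a,5,6,8a-octahydronaphthalen-5-yl acetate, via magnesium carbenoid 16 (not isolated), via magnesium enolate 17 (not isolated)
Conditions: i-PrMgCl·LiCl (3.1 equiv), THF, −78 → −25 °C; acetone, −78 °C; aq NH4Cl
Reagents that add atoms: none
Why: Proposed new method: two equivalents of turbo-Grignard turn both hydroxyls into magnesium alkoxides and the third performs Br/Mg exchange on CHBr2; in the resulting magnesium β-oxido carbenoid 16 the C-1–C-7a σ-bond (tertiary and allylic, so a better migrating group than the C-2 methylene) displaces bromide in a 1,2-shift with retention at C-7a, which enlarges the cyclopentane to the cyclohexanone and forms the C-1–C-8a bond of ring A; the enolate 17 is nucleophilic only at the inserted carbon, so acetone is attached exactly at C-1 (configuration there is inconsequential), and the low temperature and absence of organolithium spare the acetate; the closest known reaction type is the lithium β-oxido carbenoid ring enlargement of cycloalkanones (dibromomethyllithium adduct plus butyllithium, more substituted α-carbon migrates) and its sulfoxide–magnesium exchange variant, neither of which has been triggered by Br/Mg exchange on an ester-bearing dibromomethyl carbinol or coupled to a ketone aldol.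

Step 9
Reactants: 18 (1R,4S,4aR,5R,6S,8aR)-6-hydroxy-1-(2-hydroxypropan-2-yl)-4,7-dimethyl-2-oxo-1,2,3,4,4a,5,6,8a-octahydronaphthalen-5-yl acetate
Product: 20 (4S,4aR,5R,6S,8aR)-4,7-dimethyl-2-oxo-1-(propan-2-ylidene)-1,2,3,4,4a,5,6,8a-octahydronaphthalene-5,6-diyl diacetate, via triacetate 19 (not isolated)
Conditions: Ac2O, Et3N, DMAP, CH2Cl2, 35 °C; then DBU, rt
Reagents that add atoms: acetic anhydride CC(=O)OC(C)=O
Why: DMAP-catalysed acetylation caps both hydroxyls, and the tertiary β-acetoxy ketone then undergoes E1cB elimination through the acidic H-1, so only the conjugated exocyclic isopropylidene can form.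

Step 10
Reactants: 20 (4S,4aR,5R,6S,8aR)-4,7-dimethyl-2-oxo-1-(propan-2-ylidene)-1,2,3,4,4a,5,6,8a-octahydronaphthalene-5,6-diyl diacetate
Product: 21 (3S,4R,4aS,5R,6S,8aR)-3-hydroxy-4,7-dimethyl-2-oxo-1-(propan-2-ylidene)-1,2,3,4,4a,5,6,8a-octahydronaphthalene-5,6-diyl diacetate
Conditions: LiHMDS (1.05 equiv), THF, −78 °C; 2-(phenylsulfonyl)-3-phenyloxaziridine; aq NH4Cl; DBU (5 mol %), CH2Cl2, rt
Reagents that add atoms: 2-(phenylsulfonyl)-3-phenyloxaziridine O=S(=O)(c1ccccc1)N1OC1c1ccccc1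
Why: Kinetic α'-deprotonation (the ketone is far more acidic than the acetates) is followed by Davis enolate hydroxylation, and brief base equilibration through the enediol funnels C-3 to the equatorial, hydrogen-bonded 3α-OH trans to the 4β-methyl, which is the conjugated α-ketol minimum.

## Compound list
1 | (S)-4-[(tert-butyldimethylsilyl)oxy]cyclopent-2-en-1-one | O=C1C=C[C@@H](O[Si](C)(C)C(C)(C)C)C1 | starting material
2 | (3S,4S)-4-[(tert-butyldimethylsilyl)oxy]-3-methylcyclopentan-1-one | O=C1C[C@H](C)[C@@H](O[Si](C)(C)C(C)(C)C)C1 | intermediate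
3 | (S)-4-methylcyclopent-2-en-1-one | O=C1C=C[C@@H](C)C1 | intermediate
4 | 3-methylbut-3-en-2-one | CC(=O)C(C)=C | starting material
5 | tert-butyldimethyl[(3-methylbuta-1,3-dien-2-yl)oxy]silane | C=C(O[Si](C)(C)C(C)(C)C)C(C)=C | intermediate
6 | (3S,3aR,7aR)-5-[(tert-butyldimethylsilyl)oxy]-3,6-dimethyl-2,3,3a,4,7,7a-hexahydro-1H-inden-1-one | C1[C@@H]2[C@@H](C)CC(=O)[C@@H]2CC(C)=C1O[Si](C)(C)C(C)(C)C | intermediate
7 | dibromomethane | BrCBr | starting material
8 | dibromomethyllithium | [Li]C(Br)Br | intermediate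
9 | (1S,3S,3aR,7aR)-5-[(tert-butyldimethylsilyl)oxy]-1-(dibromomethyl)-3,6-dimethyl-2,3,3a,4,7,7a-hexahydro-1H-inden-1-ol | C1[C@@H]2[C@@H](C)C[C@@](O)(C(Br)Br)[C@@H]2CC(C)=C1O[Si](C)(C)C(C)(C)C | intermediate
10 | (1S,3S,3aR,7aS)-1-(dibromomethyl)-1-hydroxy-3,6-dimethyl-1,2,3,3a,4,7a-hexahydro-5H-inden-5-one | C1[C@@H]2[C@@H](C)C[C@@](O)(C(Br)Br)[C@@H]2C=C(C)C1=O | intermediate
11 | (1S,3S,3aR,4S,7aR)-1-(dibromomethyl)-1-hydroxy-3,6-dimethyl-5-oxo-2,3,3a,4,5,7a-hexahydro-1H-inden-4-yl acetate | CC(=O)O[C@H]1[C@@H]2[C@@H](C)C[C@@](O)(C(Br)Br)[C@@H]2C=C(C)C1=O | intermediate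
12 | (1S,3S,3aR,7aR)-1-(dibromomethyl)-3,6-dimethyl-1,5-bis[(trimethylsilyl)oxy]-2,3,3a,7a-tetrahydro-1H-inden-4-yl acetate | CC(=O)OC=1[C@@H]2[C@@H](C)C[C@@](O[Si](C)(C)C)(C(Br)Br)[C@@H]2C=C(C)C=1O[Si](C)(C)C | intermediate
13 | (1S,3S,3aR,4R,7aR)-1-(dibromomethyl)-1-hydroxy-3,6-dimethyl-5-oxo-2,3,3a,4,5,7a-hexahydro-1H-inden-4-yl acetate | CC(=O)O[C@@H]1[C@@H]2[C@@H](C)C[C@@](O)(C(Br)Br)[C@@H]2C=C(C)C1=O | intermediate
14 | (1S,3S,3aR,4R,5S,7aR)-1-(dibromomethyl)-1,5-dihydroxy-3,6-dimethyl-2,3,3a,4,5,7a-hexahydro-1H-inden-4-yl acetate | CC(=O)O[C@@H]1[C@@H]2[C@@H](C)C[C@@](O)(C(Br)Br)[C@@H]2C=C(C)[C@@H]1O | intermediate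
15 | acetone | CC(C)=O | starting material
16 | bis(chloromagnesium alkoxide) of 14 bearing a bromo(chloromagnesio)methyl group at C-1 | CC(=O)O[C@@H]1[C@@H]2[C@@H](C)C[C@@](O[Mg]Cl)(C(Br)[Mg]Cl)[C@@H]2C=C(C)[C@@H]1O[Mg]Cl | intermediate
17 | ring-enlarged chloromagnesium C-2/C-1 enolate (6-O-MgCl; 5α-OAc) | CC(=O)O[C@@H]1[C@@H]2[C@@H](C)CC(O[Mg]Cl)=C[C@@H]2C=C(C)[C@@H]1O[Mg]Cl | intermediate
18 | (1R,4S,4aR,5R,6S,8aR)-6-hydroxy-1-(2-hydroxypropan-2-yl)-4,7-dimethyl-2-oxo-1,2,3,4,4a,5,6,8a-octahydronaphthalen-5-yl acetate | CC(=O)O[C@@H]1[C@@H]2[C@@H](C)CC(=O)[C@@H](C(C)(C)O)[C@@H]2C=C(C)[C@@H]1O | intermediate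
19 | (1R,4S,4aR,5R,6S,8aR)-1-(2-acetoxypropan-2-yl)-4,7-dimethyl-2-oxo-1,2,3,4,4a,5,6,8a-octahydronaphthalene-5,6-diyl diacetate | CC(=O)O[C@@H]1[C@@H]2[C@@H](C)CC(=O)[C@@H](C(C)(C)OC(C)=O)[C@@H]2C=C(C)[C@@H]1OC(C)=O | intermediate
20 | (4S,4aR,5R,6S,8aR)-4,7-dimethyl-2-oxo-1-(propan-2-ylidene)-1,2,3,4,4a,5,6,8a-octahydronaphthalene-5,6-diyl diacetate | CC(=O)O[C@@H]1[C@@H]2[C@@H](C)CC(=O)C(=C(C)C)[C@@H]2C=C(C)[C@@H]1OC(C)=O | intermediate
21 | (3S,4R,4aS,5R,6S,8aR)-3-hydroxy-4,7-dimethyl-2-oxo-1-(propan-2-ylidene)-1,2,3,4,4a,5,6,8a-octahydronaphthalene-5,6-diyl diacetate | CC(=O)O[C@@H]1[C@@H]2[C@@H](C)[C@H](O)C(=O)C(=C(C)C)[C@@H]2C=C(C)[C@@H]1OC(C)=O | target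

## Step count
- **Total steps:** 10.
- **Longest linear sequence:** 9 (1 → 3 → 6 → 9 → 10 → 11 → 14 → 18 → 20 → 21).

## Steps most likely to fail

**Step 8 (proposed new ring enlargement/aldol).**
- Risks: β-oxide elimination to a vinyl bromide, attack of the Grignard reagent on the acetate, migration of C-2, or retro-aldol.
- Fallback: it uses known chemistry, sets out from 14 and returns at 20.
- Excess n-BuLi (7 equiv, THF, −95 → 0 °C) deprotonates both hydroxyls. It sacrifices the acetate and performs Br/Li exchange to give the classical lithium β-oxido carbenoid F2.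
- F2 rearranges to the lithium enolate F3. Acetone at −78 °C then gives the triol ketone F4.
- Peracetylation of F4 under the step 9 conditions (3 equiv Ac2O) passes through 19 and gives 20 with DBU.

**Step 7 (resetting C-4 and reducing C-5).**
- Risks: γ-enolisation at C-7a, unselective protonation, or α-face hydride attack.
- Fallback: it sets out from 10 and returns at 14. It sets C-4 by SN2 inversion instead of protonation.
- LiHMDS (2.1 equiv) and the Davis oxaziridine hydroxylate the α'-enolate from the β-face to give the 4β-hydroxy enone F1.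
- Mitsunobu reaction with AcOH (PPh3, DIAD) inverts C-4 to give 13, now isolated. Luche reduction of 13 gives 14.

**Step 10 (late enolate oxidation beside two acetates).**
- Risks: γ-deprotonation at the isopropylidene methyls, acetate enolisation, or incomplete epimerisation.
- Fallback: it sets out from 20 and returns at 21, and it avoids strong base.
- Mn(OAc)3 α'-acetoxylation at C-3 (PhH, reflux, equatorial product) gives the triacetate F5.
- The activated α-keto acetate of F5 is then cleaved selectively with KHCO3 in MeOH at 0 °C to give 21.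

## Further compounds
F1 | step 7 | (1S,3S,3aR,4S,7aR)-1-(dibromomethyl)-1,4-dihydroxy-3,6-dimethyl-1,2,3,3a,4,7a-hexahydro-5H-inden-5-one | O[C@H]1[C@@H]2[C@@H](C)C[C@@](O)(C(Br)Br)[C@@H]2C=C(C)C1=O
F2 | step 8 | trilithium alkoxide of the deacetylated triol bearing a bromo(lithio)methyl group at C-1 | [Li]O[C@@H]1[C@@H]2[C@@H](C)C[C@@](O[Li])(C([Li])Br)[C@@H]2C=C(C)[C@@H]1O[Li]
F3 | step 8 | ring-enlarged lithium C-2/C-1 enolate with 5,6-bis(lithium alkoxide) | [Li]O[C@@H]1[C@@H]2[C@@H](C)CC(O[Li])=C[C@@H]2C=C(C)[C@@H]1O[Li]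
F4 | step 8 | (1R,4S,4aR,5R,6S,8aR)-5,6-dihydroxy-1-(2-hydroxypropan-2-yl)-4,7-dimethyl-3,4,4a,5,6,8a-hexahydronaphthalen-2(1H)-one | O[C@@H]1[C@@H]2[C@@H](C)CC(=O)[C@@H](C(C)(C)O)[C@@H]2C=C(C)[C@@H]1O
F5 | step 10 | (3S,4R,4aS,5R,6S,8aR)-4,7-dimethyl-2-oxo-1-(propan-2-ylidene)-1,2,3,4,4a,5,6,8a-octahydronaphthalene-3,5,6-triyl triacetate | CC(=O)O[C@@H]1[C@@H]2[C@@H](C)[C@H](OC(C)=O)C(=O)C(=C(C)C)[C@@H]2C=C(C)[C@@H]1OC(C)=O
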